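Minutes of half-life of Q: count every flask in them, where the half-life is the time in which Q halves with E held at its charge, and choose the next flask by how many of them fit into its time.

| flask | Q | E | temperature | remark | time |
|---|---|---|---|---|---|
| Wednesday's | 0.15 M | 0.46 M | 62 °C | run made earlier |  |
| Tuesday's | 0.35 M | 0.46 M | 112 °C | run made earlier |  |
| north-east | 0.23 M | 0.460 M | 70 °C |  | 8.0 min |
| east | 0.23 M | 0.460 M | 40 °C |  | 8.0 min |
| north-west | 0.23 M | 0.460 M | 100 °C |  | 8.0 min |
| north | 0.23 M | 0.460 M | 130 °C |  | 8.0 min |

- Wednesday's (time / min: X / %): 0.417: 0.9; 1.33: 3.4; 2.50: 6.2; 4.00: 9.9; 5.00: 11.7; 6.00: 14.1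
- Tuesday's (time / s: X / %): 10.0: 9.5; 15.0: 10.4; 25.0: 19.7; 30.0: 21.4; 40.0: 27.3; 50.0: 30.5

(readings scatter by 1 percentage point)

- the best flask by amount of X, in percent of the Q charged; "all alike" if 1.5 percentage points covers them all (north-east / east / north-west / north / all alike)
- amount of X at the end, in percent of the Q charged, north-east
- amount of X at the end, in percent of the Q charged, east
- amount of X at the end, in percent of the Q charged, north-west
- amount of X at the end, in percent of the Q charged, north

- the numbers in the tables scatter with a standard deviation of 1 percentage point

Take the last reading of each run, with its scatter, as first order in Q and first in E, with E at its mean over the run. Wednesday's run gives 0.0564 M⁻¹ min⁻¹ at 62 °C and Tuesday's run gives 1.07 M⁻¹ min⁻¹ at 112 °C, so the activation energy reads 63.3 kJ mol⁻¹.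

Carry that constant to each flask and divide the natural log of two by the constant times the E charge, a pseudo-first-order view. This gives the half-life of Q: 2.65 min in north-west and 0.581 min in north.

North-east has 15.7 min and east 132 min, both longer than the 8.0 min allowed, so drop these two: they reckon to 29.8% and 4.11% of Q turned over.

North-west holds 3.02 half-lives and north 13.8. X rises from reading to reading in both runs and ends at 30.5% in Tuesday's run, so the readings say nothing of X at higher conversion, but X is a mono adduct and E stands at twice Q in these flasks, so further addition stays open. Charge north-west, not north, because north keeps its X beside E for more half-lives, while north-west already turns over 87.7% of Q by this reckoning.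

The forecast differs: it picks north, with 28% in north-east, 4% in east, 77% in north-west and 90% in north, though it grants that “Either could cut the hot flasks, particularly north”.

The flasks give 26.7% in north-east, 3.95% in east, 57.3% in north-west and 39.6% in north, so the best is north-west.

    Q + E → X (k = 0.0103 M⁻¹ s⁻¹, Ea = 65.0 kJ mol⁻¹)
    E + X → D (k = 0.00349 M⁻¹ s⁻¹, Ea = 62.0 kJ mol⁻¹)
    E + D ⇌ J (K = 3.71 M⁻¹, k = 0.0207 M⁻¹ s⁻¹, Ea = 70.0 kJ mol⁻¹, ΔH = −30.0 kJ mol⁻¹)
    (constants at 100 °C)

North-west took 2.91 min for its first half-life of Q against the reckoned 2.65 min; at 8.00 min it stands at a reckoned 3.02 half-lives, and X is then made 1.13 times as fast as it is used up, each step taken net. North took 0.610 min against the reckoned 0.581 min and stands at a reckoned 13.8 half-lives, and its X has fallen from 52.6% at 4.00 min to 39.6% at 8.00 min.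

Readings and results were generated by integration on assumed constants; the scatter is artificial.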